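## Structural features

The target is a chalcone: ring A and ring B are benzene rings joined by an (E)-prop-2-en-1-one unit, with the carbonyl carbon on C-1' of ring A and the β-carbon on C-1 of ring B. Ring A carries hydroxyls at C-2' and C-4' and a 3-methylbut-2-enyl (prenyl) group at C-3', the carbon between them; ring B carries a hydroxyl at C-4 and, ortho to it at C-3, a 2-hydroxy-3-methylbut-3-enyl chain. The only stereocentre is the carbinol carbon C-2'' of that chain (R); it has no stereogenic neighbour, so a reagent must set it, and as a secondary allylic alcohol between a benzylic CH2 and an isopropenyl group it should afterwards be kept away from ionising acid. The fragile groups are the 2'-hydroxychalcone (oxa-Michael closure to a flavanone in acid or strong base), each phenol with its ortho five-carbon chain (acid closes chromans or dihydrobenzofurans), the enone as a Michael acceptor, and four C=C bonds open to electrophiles and oxidants. The real difficulty is regiochemical, since C-3' and not C-5' must carry the prenyl group and substitution of a 2,4-dihydroxyaryl ketone does not separate these positions cleanly; a second difficulty is to unveil three hydroxyls at the end without acid. The key step exploits the fact that O-2', C-3', O-4' of ring A map onto cyclohexane-1,3-dione: C-3' is its C-2 (the only carbon that alkylates), C-1' is the α' carbon of its mono-enol ether (the carbon a kinetic enolate acylates), and C-5'/C-6' are the saturated carbons whose hydrogens are lost when ring A is aromatised through a selenoxide at C-1'.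

## Logic of the disconnections

27 to 26. Three O–Si bonds are cut (O-4', O-4, O-2''). All three hydroxyls are carried as silyl ethers so that one buffered fluoride treatment, with no acid, ends the synthesis; an acetal-based scheme was set aside because its removal needs acid next to the ortho-prenyl phenol, the hydroxychalcone and the allylic alcohol. The gain is that phenol acidity and the free alcohol are absent from all earlier steps. The forward step must cleave a hindered secondary silyl ether completely without base-induced flavanone closure.

26 to 21. No skeletal bond is cut. Ring A is taken back to its dihydro level by adding hydrogen to C-1' and C-6', which turns the 2'-hydroxyaryl ketone into a 6-acyl-3-silyloxycyclohex-2-enone. The gain is that the whole substitution pattern of ring A becomes the outcome of enolate chemistry on a symmetric dione. The forward step must introduce the C-1'=C-6' double bond with a reagent that ignores four alkenes and can eliminate in one direction only.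

21 to 4 and 19. The C-1'–C(=O) bond is cut. This divides the molecule into two halves of similar size and places the joining step just before the key step. The forward step needs kinetic α' deprotonation of 4, attack of the enolate at the acyl carbon of 19 rather than at its β-carbon or through oxygen, and two equivalents of enolate because 21 is more acidic than 4.

19 to 18, then to 16 and 17. The acyl C–N bond is cut (activation only), then the C-1–Cβ bond between ring B and the alkene. The bromine of 16 sits para to the ring B oxygen, where bromination of the parent phenol places it, and 17 supplies the three-carbon acid with E geometry. The forward step must insert into the C–Br bond in the presence of a 1,1-disubstituted alkene and keep two silyl ethers intact at about 90 °C.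

16 to 15, then to 13. The carbinol O–Si bond is cut, then the C-2''–H bond, which leads back to a prochiral ketone. The stereocentre then comes from catalyst control on a flat carbonyl with two clearly different flanks. The forward step must discriminate CH2Ar from isopropenyl and avoid hydroboration and conjugate reduction.

13 to 10 and 11, then 10 to 8, 6 and 5. The C-2''–C-3'' bond is cut, then the amide C–N bond, the phenolic O–Si bond and the C-5–Br bond. 5 already holds ring B with its oxygen and the two-carbon acid chain in the right ortho relation. The forward steps need single addition of 11, masking of the phenol before the ketone exists (a free ortho-hydroxybenzyl ketone would close to a hemiketal and dehydrate to a benzofuran), and para-selective bromination.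

4 to 3, then to 1 and 2. The enol O–Si bond is cut, then the C-3'–prenyl bond. 3 is symmetric, so C-alkylation can occur only between the carbonyls and O-silylation gives one constitution. The forward steps need C- over O-alkylation and mono-alkylation.

## Other disconnections considered

Alternative 1: The cut is at the two C–O bonds of an epoxide on the ring B prenyl group, so that C-2'' is set on a complete, achiral chalcone; the ring A prenyl group is stored as a 4'-O-(1,1-dimethylallyl) ether. In the forward key step the chalcone (E)-1-[2-hydroxy-4-(2-methylbut-3-en-2-yloxy)phenyl]-3-[4-(methoxymethoxy)-3-(3-methylbut-2-enyl)phenyl]prop-2-en-1-one A2 would be epoxidised by a chiral dioxirane (fructose-derived ketone catalyst, its enantiomer chosen to give the R epoxide; peroxymonosulfate as oxidant) to (E)-1-[2-hydroxy-4-(2-methylbut-3-en-2-yloxy)phenyl]-3-{3-[((R)-3,3-dimethyloxiran-2-yl)methyl]-4-(methoxymethoxy)phenyl}prop-2-en-1-one A1. A1 would then need epoxide-to-allylic-alcohol isomerisation, Claisen rearrangement of the allyl group from O-4' to C-3', and acetal cleavage.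
- In favour: the stereocentre is made late and catalytically from the achiral chalcone A2; the trisubstituted alkene of A2 is the only good dioxirane substrate, because the stored group has a monosubstituted alkene and the enone is electron-poor; A2 itself comes from a classical aldol condensation.
- Against: the oxidation runs in basic buffer on a substrate with a free phenol and an enone open to peroxide anion. The isomerisation of A1 must remove a methyl hydrogen and not a benzylic one, and the usual reagents (hindered amide bases, aluminium alkoxides at high temperature) threaten the enone through addition or Meerwein–Ponndorf–Verley reduction. The Claisen rearrangement can deliver to C-3' or C-5' and needs heat that also favours flavanone closure. The last step is acidic.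
- Comparison: on step economy Alternative 1 is the equal of the chosen plan or slightly better, and on enantiocontrol the two are equals (catalyst control on an unhindered π system in both). On structure the chosen plan is stronger, because C-3' is fixed by constitution rather than by the preference of a sigmatropic shift. On mechanism the chosen plan leaves one mild operation after its key step, whereas Alternative 1 runs three further reactions on the finished, sensitive chalcone A1.

Alternative 2: The cut is at C-1'–C-2' and C-5'–C-6', so that ring A is made by cycloaddition. In the forward key step the diene 1-methoxy-2-(3-methylbut-2-enyl)-1,3-bis(trimethylsilyloxy)buta-1,3-diene A4 would add across the terminal alkyne of the enynone (E)-1-{3-[(R)-2-(tert-butyldimethylsilyloxy)-3-methylbut-3-enyl]-4-(tert-butyldimethylsilyloxy)phenyl}pent-1-en-4-yn-3-one A5 in a Diels–Alder reaction. Loss of the C-1 methoxy group and of the trimethylsilyl groups would then give the chalcone (E)-3-{3-[(R)-2-(tert-butyldimethylsilyloxy)-3-methylbut-3-enyl]-4-(tert-butyldimethylsilyloxy)phenyl}-1-[2,4-dihydroxy-3-(3-methylbut-2-enyl)phenyl]prop-2-en-1-one A3.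
- In favour: two C–C bonds form in one step; the polarity of A4 and A5 fixes the regiochemistry; ring A needs no protecting group and no dehydrogenation; A3 needs only a fluoride step to reach the target.
- Against: A4 is a fully substituted, hydrolytically labile ketene acetal whose 2-substituent lowers its reactivity. A5 is a cross-conjugated enynone with two acceptor sites and a terminal ynone prone to polymerisation. The cycloadduct can aromatise by losing either the methoxy or the silyloxy group from the same carbon, so that part of the material would keep a methyl group on O-2' instead of arriving at A3.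
- Comparison: regiochemical security of ring A is equal in principle, since both plans build the 1,3-dioxygen pattern before the ring is aromatic. Alternative 2 is better in bond economy and probably one or two steps shorter, and its end is as mild as that of the chosen plan. The chosen plan is stronger on mechanism: it uses a stable dione and stepwise polar reactions with separate control points, while Alternative 2 stakes the route on one reaction between the two sensitive partners A4 and A5.

Alternative 3: The cut is at both bonds to the carbonyl carbon. In the forward key step zerovalent palladium would insert into the C–I bond of the aryl iodide 1-iodo-2,4-bis(methoxymethoxy)-3-(3-methylbut-2-enyl)benzene A7, take up carbon monoxide A9, and add the acyl group to the terminal carbon of the styrene (R)-tert-butyl{1-[2-(methoxymethoxy)-5-vinylphenyl]-3-methylbut-3-en-2-yloxy}dimethylsilane A8. β-Hydride elimination would then give the chalcone (E)-1-[2,4-bis(methoxymethoxy)-3-(3-methylbut-2-enyl)phenyl]-3-{3-[(R)-2-(tert-butyldimethylsilyloxy)-3-methylbut-3-enyl]-4-(methoxymethoxy)phenyl}prop-2-en-1-one A6.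
- In favour: it is the most convergent plan; A7 is accessible regioselectively by directed metalation, A8 by vinylation of the same ring B chemistry used here; no enolate acylation and no selenium are needed; the E alkene of A6 follows from the elimination.
- Against: carbonylative vinylation competes with direct arylation of A8 before A9 is taken up. A7 is electron-rich and ortho-substituted. The reaction needs gas pressure and heat in the presence of two other alkenes. A6 carries three acetals, so the end is acidic, the weakness the chosen plan avoids.
- Comparison: Alternative 3 is better in convergence and step count, and equal in stereocontrol and in the regiochemical security of ring A. The chosen plan is stronger in the reliability of its bond-forming steps and in the mildness of the final deprotection.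

Key step: step 12

Assumptions and conventions:
- Primed locants refer to ring A, unprimed to ring B, doubly primed to the five-carbon chain on ring B.
- C-6 of 21 (the future C-1') is the methine of an enolised β-diketone; it is configurationally labile, is drawn without configuration, and is destroyed in step 12.
- Covalent intermediates that persist until the next reagent or the quench are numbered, as are enolates made with a strong base before the electrophile is added. Salts that differ from a numbered compound only by a proton removed by KOH, carbonate or an amine are not numbered.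
- LiN(i-Pr)2, isopropenylmagnesium bromide and catecholborane are used as commercial solutions.

## Route

Step 1
Reactants: 1 cyclohexane-1,3-dione; 2 1-bromo-3-methylbut-2-ene
Product: 3 2-(3-methylbut-2-enyl)cyclohexane-1,3-dione
Conditions: KOH (1.0 equiv), H2O, 0 °C → rt; acidify to pH 4
Reagents that add atoms: none
Why: C-alkylation of a cyclic 1,3-dione enolate with an allylic bromide (SN2); in water the enolate oxygens are hydrogen-bonded, which favours attack through C-2, and a slight excess of 1 limits double alkylation. The symmetric dione can carry the prenyl group only on the carbon between the carbonyls, which becomes C-3'.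

Step 2
Reactants: 3 2-(3-methylbut-2-enyl)cyclohexane-1,3-dione
Product: 4 2-(3-methylbut-2-enyl)-3-(triisopropylsilyloxy)cyclohex-2-en-1-one
Conditions: i-Pr3SiOTf, Et3N, CH2Cl2, 0 °C
Reagents that add atoms: triisopropylsilyl trifluoromethanesulfonate, CC(C)[Si](OS(=O)(=O)C(F)(F)F)(C(C)C)C(C)C
Why: O-silylation of the enolised dione (silicon is oxophilic); because 3 is symmetric only one vinylogous silyl ester can form. The bulky triisopropylsilyl group should survive chromatography and lithium amide base, and after aromatisation it becomes an aryl silyl ether that fluoride removes.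

Step 3
Reactants: 5 2-hydroxyphenylacetic acid
Product: 6 2-(5-bromo-2-hydroxyphenyl)acetic acid
Conditions: N-bromosuccinimide (1.0 equiv), MeCN, 0 °C
Reagents that add atoms: N-bromosuccinimide, O=C1CCC(=O)N1Br
Why: Electrophilic aromatic bromination; the hydroxyl directs to its para position C-5, which is favoured over the ortho position in acetonitrile, and one equivalent at 0 °C should limit dibromination.

Step 4
Reactants: 6 2-(5-bromo-2-hydroxyphenyl)acetic acid
Product: 8 2-[5-bromo-2-(triisopropylsilyloxy)phenyl]acetic acid, via bis-silyl derivative 7 (not isolated)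
Conditions: i-Pr3SiCl (2.3 equiv), imidazole, DMF, rt; then K2CO3, MeOH–THF–H2O, 0 °C; cold dilute HCl to pH 4
Reagents that add atoms: triisopropylsilyl chloride, CC(C)[Si](Cl)(C(C)C)C(C)C
Why: Silylation of phenol and acid followed by selective hydrolysis of the much more labile silyl ester; the hindered aryl silyl ether should survive brief cold carbonate. The phenol must be masked before the ketone of 13 exists, since a free ortho-hydroxybenzyl ketone would close to a hemiketal and dehydrate to a benzofuran.

Step 5
Reactants: 8 2-[5-bromo-2-(triisopropylsilyloxy)phenyl]acetic acid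
Product: 10 2-[5-bromo-2-(triisopropylsilyloxy)phenyl]-N-methoxy-N-methylacetamide, via acyl imidazolide 9 (not isolated)
Conditions: 1,1'-carbonyldiimidazole, CH2Cl2, rt; then MeNH(OMe)·HCl, rt
Reagents that add atoms: N,O-dimethylhydroxylamine hydrochloride, CNOC.Cl
Why: Amide formation through the acyl imidazolide; the hydroxylamine displaces imidazole and gives the N-methoxy-N-methylamide needed for single addition in step 6.

Step 6
Reactants: 10 2-[5-bromo-2-(triisopropylsilyloxy)phenyl]-N-methoxy-N-methylacetamide; 11 isopropenylmagnesium bromide
Product: 13 1-[5-bromo-2-(triisopropylsilyloxy)phenyl]-3-methylbut-3-en-2-one, via magnesium chelate 12 (not isolated)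
Conditions: THF, −20 → 0 °C; poured into cold 1 M HCl
Reagents that add atoms: none
Why: Weinreb ketone synthesis: the alkenyl Grignard reagent adds once and the chelated tetrahedral adduct survives until the quench, so no tertiary alcohol forms; aryl bromide and silyl ether are inert to the reagent at 0 °C. The cold acidic inverse quench protonates the released hydroxylamine before it can add to the new enone.

Step 7
Reactants: 13 1-[5-bromo-2-(triisopropylsilyloxy)phenyl]-3-methylbut-3-en-2-one
Product: 15 (2R)-1-[5-bromo-2-(triisopropylsilyloxy)phenyl]-3-methylbut-3-en-2-ol, via catechol borate ester 14 (not isolated)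
Conditions: (S)-2-methyl-CBS-oxazaborolidine (0.2 equiv), catecholborane, toluene, −78 °C; MeOH, then aq. Na2CO3 wash
Reagents that add atoms: none
Why: Corey–Bakshi–Shibata reduction: the ketone binds the catalyst boron anti to its larger flank, here the α-branched isopropenyl group, and hydride comes from the coordinated borane to one face; with the (S)-catalyst and isopropenyl ranking above CH2Ar this corresponds to the (R)-carbinol, by analogy with aryl methyl ketones and α-substituted enones. Catecholborane at −78 °C should not hydroborate the 1,1-disubstituted alkene, and the catalysed 1,2-reduction should outrun conjugate reduction.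

Step 8
Reactants: 15 (2R)-1-[5-bromo-2-(triisopropylsilyloxy)phenyl]-3-methylbut-3-en-2-ol
Product: 16 (R)-{4-bromo-2-[2-(tert-butyldimethylsilyloxy)-3-methylbut-3-enyl]phenoxy}triisopropylsilane
Conditions: t-BuMe2SiCl, imidazole, DMF, rt
Reagents that add atoms: tert-butyldimethylsilyl chloride, CC(C)(C)[Si](C)(C)Cl
Why: Standard silylation of a secondary alcohol; it prevents self-acylation in steps 10 and 11, and the stereocentre is not touched because only the O–H bond reacts.

Step 9
Reactants: 16 (R)-{4-bromo-2-[2-(tert-butyldimethylsilyloxy)-3-methylbut-3-enyl]phenoxy}triisopropylsilane; 17 acrylic acid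
Product: 18 (E)-3-{3-[(R)-2-(tert-butyldimethylsilyloxy)-3-methylbut-3-enyl]-4-(triisopropylsilyloxy)phenyl}acrylic acid
Conditions: Pd(OAc)2 (5 mol %), P(o-tolyl)3, Et3N, MeCN, 90 °C
Reagents that add atoms: none
Why: Heck reaction: zerovalent palladium formed from Pd(OAc)2 and the phosphine inserts into the C–Br bond, the arylpalladium adds to the acrylate with aryl on the terminal carbon, and syn β-hydride elimination gives the E acid. The electron-poor monosubstituted alkene of 17 should react far faster than the 1,1-disubstituted alkene of 16, and no ring can form from C-1 to the meta side chain.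

Step 10
Reactants: 18 (E)-3-{3-[(R)-2-(tert-butyldimethylsilyloxy)-3-methylbut-3-enyl]-4-(triisopropylsilyloxy)phenyl}acrylic acid
Product: 19 (E)-1-(1H-benzotriazol-1-yl)-3-{3-[(R)-2-(tert-butyldimethylsilyloxy)-3-methylbut-3-enyl]-4-(triisopropylsilyloxy)phenyl}prop-2-en-1-one
Conditions: 1-(methylsulfonyl)benzotriazole, Et3N, THF, 60 °C
Reagents that add atoms: 1-(methylsulfonyl)-1H-benzotriazole, CS(=O)(=O)n1nnc2ccccc21
Why: The carboxylate attacks sulfur to give a transient mixed carboxylic–sulfonic anhydride, which the released benzotriazolide acylates at once; the medium stays basic, so silyl ethers and the stereocentre are untouched. N-Acylbenzotriazoles are stable acyl donors that favour C- over O-acylation of ketone enolates.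

Step 11
Reactants: 4 2-(3-methylbut-2-enyl)-3-(triisopropylsilyloxy)cyclohex-2-en-1-one; 19 (E)-1-(1H-benzotriazol-1-yl)-3-{3-[(R)-2-(tert-butyldimethylsilyloxy)-3-methylbut-3-enyl]-4-(triisopropylsilyloxy)phenyl}prop-2-en-1-one
Product: 21 (E)-6-{3-[3-((R)-2-(tert-butyldimethylsilyloxy)-3-methylbut-3-enyl)-4-(triisopropylsilyloxy)phenyl]acryloyl}-2-(3-methylbut-2-enyl)-3-(triisopropylsilyloxy)cyclohex-2-en-1-one, via lithium dienolate 20 (not isolated)
Conditions: LiN(i-Pr)2 (2.2 equiv), 4 (2.2 equiv), THF, −78 °C; then 19 (1.0 equiv), −78 → −40 °C; sat. aq. NH4Cl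
Reagents that add atoms: none
Why: Kinetic deprotonation of a 3-oxy-cyclohex-2-enone by a lithium amide occurs at the α' carbon and gives the cross-conjugated dienolate, which is C-acylated by the N-acylbenzotriazole (Claisen-type acylation; at −78 °C addition to the activated acyl carbon should be preferred to conjugate addition). Two equivalents of enolate are used because 21 is more acidic than 4 and is deprotonated as it forms; the excess 4 is recovered. The new methine is part of an enolised β-diketone, so no configuration has to be controlled.

Step 12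
Reactants: 21 (E)-6-{3-[3-((R)-2-(tert-butyldimethylsilyloxy)-3-methylbut-3-enyl)-4-(triisopropylsilyloxy)phenyl]acryloyl}-2-(3-methylbut-2-enyl)-3-(triisopropylsilyloxy)cyclohex-2-en-1-one
Product: 26 (E)-3-{3-[(R)-2-(tert-butyldimethylsilyloxy)-3-methylbut-3-enyl]-4-(triisopropylsilyloxy)phenyl}-1-[2-hydroxy-3-(3-methylbut-2-enyl)-4-(triisopropylsilyloxy)phenyl]prop-2-en-1-one, via sodium enolate 22 (not isolated), via phenylselenide 23 (not isolated), via selenoxide 24 (not isolated), via dienone tautomer 25 (not isolated)
Conditions: NaH (1.05 equiv), THF, 0 °C; PhSeCl (1.05 equiv), −78 °C; mCPBA (1.05 equiv), CH2Cl2, −78 °C; i-Pr2NH, −78 → 0 °C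
Reagents that add atoms: none
Why: NaH removes the β-diketone proton, and the enolate can take the selenium electrophile only at C-1', the one carbon between two carbonyls, because C-3' is tied up in the silyl enol ether; this gives the quaternary selenide. mCPBA at −78 °C oxidises selenium much faster than it epoxidises an alkene, and the selenoxide undergoes syn elimination through a five-membered transition state; the only β-hydrogens are on C-6', so the new double bond is C-1'=C-6'. The cross-conjugated dienone is the keto tautomer of a phenol and tautomerises by moving a C-5' hydrogen to the C-2' oxygen, giving aromatic ring A with a free, chelated 2'-OH and the 4'-oxygen still silylated. The closest known reaction types are α-selenenylation and selenoxide elimination of β-dicarbonyl compounds and the dehydrogenation of 2-acylcyclohexenones and cyclohexane-1,3-dione enol ethers to phenols. No ring is closed and no stereocentre is created; the labile centre of 21 disappears and C-2'' is not involved. The selectivity needed is chemoselectivity for the enolate over four alkenes: the preformed enolate should react with PhSeCl at −78 °C far faster than any alkene, one equivalent of cold peracid is used instead of aqueous H2O2 (which with seleninic acid would form an epoxidising peroxy acid), and i-Pr2NH intercepts PhSeOH before it can add to the prenyl groups. Working at or below 0 °C should also keep the enolate oxygen from adding to the β-carbon of the enone.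

Step 13
Reactants: 26 (E)-3-{3-[(R)-2-(tert-butyldimethylsilyloxy)-3-methylbut-3-enyl]-4-(triisopropylsilyloxy)phenyl}-1-[2-hydroxy-3-(3-methylbut-2-enyl)-4-(triisopropylsilyloxy)phenyl]prop-2-en-1-one
Product: 27 (E)-1-[2,4-dihydroxy-3-(3-methylbut-2-enyl)phenyl]-3-{4-hydroxy-3-[(R)-2-hydroxy-3-methylbut-3-enyl]phenyl}prop-2-en-1-one
Conditions: n-Bu4NF (4 equiv), AcOH (4 equiv), THF, 0 °C → rt
Reagents that add atoms: none
Why: Fluoride-mediated cleavage of two aryl silyl ethers (fast, phenoxide leaving groups) and of the secondary alkyl silyl ether (slower); acetic acid buffers the phenoxides so that the 2'-oxygen should not add to the enone, and no acid strong enough to close the prenyl or hydroxyalkenyl chains onto the phenols is present. C-2'' keeps its configuration because only O–Si bonds are broken.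

## Compound list

1 | cyclohexane-1,3-dione | O=C1CCCC(=O)C1 | starting material
2 | 1-bromo-3-methylbut-2-ene | CC(C)=CCBr | starting material
3 | 2-(3-methylbut-2-enyl)cyclohexane-1,3-dione (drawn as diketone) | CC(C)=CCC1C(=O)CCCC1=O | intermediate
4 | 2-(3-methylbut-2-enyl)-3-(triisopropylsilyloxy)cyclohex-2-en-1-one | CC(C)=CCC1=C(O[Si](C(C)C)(C(C)C)C(C)C)CCCC1=O | intermediate
5 | 2-hydroxyphenylacetic acid | OC(=O)Cc1ccccc1O | starting material
6 | 2-(5-bromo-2-hydroxyphenyl)acetic acid | OC(=O)Cc1cc(Br)ccc1O | intermediate
7 | triisopropylsilyl 2-[5-bromo-2-(triisopropylsilyloxy)phenyl]acetate | CC(C)[Si](OC(=O)Cc1cc(Br)ccc1O[Si](C(C)C)(C(C)C)C(C)C)(C(C)C)C(C)C | intermediate (not isolated)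
8 | 2-[5-bromo-2-(triisopropylsilyloxy)phenyl]acetic acid | OC(=O)Cc1cc(Br)ccc1O[Si](C(C)C)(C(C)C)C(C)C | intermediate
9 | 2-[5-bromo-2-(triisopropylsilyloxy)phenyl]-1-(imidazol-1-yl)ethan-1-one | O=C(Cc1cc(Br)ccc1O[Si](C(C)C)(C(C)C)C(C)C)n1ccnc1 | intermediate (not isolated)
10 | 2-[5-bromo-2-(triisopropylsilyloxy)phenyl]-N-methoxy-N-methylacetamide | CON(C)C(=O)Cc1cc(Br)ccc1O[Si](C(C)C)(C(C)C)C(C)C | intermediate
11 | isopropenylmagnesium bromide | C=C(C)[Mg]Br | starting material
12 | bromomagnesium alkoxide of the tetrahedral adduct of 10 and 11 | C=C(C)C(O[Mg]Br)(N(C)OC)Cc1cc(Br)ccc1O[Si](C(C)C)(C(C)C)C(C)C | intermediate (not isolated)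
13 | 1-[5-bromo-2-(triisopropylsilyloxy)phenyl]-3-methylbut-3-en-2-one | C=C(C)C(=O)Cc1cc(Br)ccc1O[Si](C(C)C)(C(C)C)C(C)C | intermediate
14 | 2-{(2R)-1-[5-bromo-2-(triisopropylsilyloxy)phenyl]-3-methylbut-3-en-2-yloxy}-1,3,2-benzodioxaborole | C=C(C)[C@H](OB1Oc2ccccc2O1)Cc1cc(Br)ccc1O[Si](C(C)C)(C(C)C)C(C)C | intermediate (not isolated)
15 | (2R)-1-[5-bromo-2-(triisopropylsilyloxy)phenyl]-3-methylbut-3-en-2-ol | C=C(C)[C@H](O)Cc1cc(Br)ccc1O[Si](C(C)C)(C(C)C)C(C)C | intermediate
16 | (R)-{4-bromo-2-[2-(tert-butyldimethylsilyloxy)-3-methylbut-3-enyl]phenoxy}triisopropylsilane | C=C(C)[C@H](O[Si](C)(C)C(C)(C)C)Cc1cc(Br)ccc1O[Si](C(C)C)(C(C)C)C(C)C | intermediate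
17 | acrylic acid | C=CC(=O)O | starting material
18 | (E)-3-{3-[(R)-2-(tert-butyldimethylsilyloxy)-3-methylbut-3-enyl]-4-(triisopropylsilyloxy)phenyl}acrylic acid | C=C(C)[C@H](O[Si](C)(C)C(C)(C)C)Cc1cc(/C=C/C(=O)O)ccc1O[Si](C(C)C)(C(C)C)C(C)C | intermediate
19 | (E)-1-(1H-benzotriazol-1-yl)-3-{3-[(R)-2-(tert-butyldimethylsilyloxy)-3-methylbut-3-enyl]-4-(triisopropylsilyloxy)phenyl}prop-2-en-1-one | C=C(C)[C@H](O[Si](C)(C)C(C)(C)C)Cc1cc(/C=C/C(=O)n2nnc3ccccc32)ccc1O[Si](C(C)C)(C(C)C)C(C)C | intermediate
20 | lithium 6-(3-methylbut-2-enyl)-5-(triisopropylsilyloxy)cyclohexa-1,5-dien-1-olate | CC(C)=CCC1=C(O[Si](C(C)C)(C(C)C)C(C)C)CCC=C1[O-].[Li+] | intermediate (not isolated)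
21 | (E)-6-{3-[3-((R)-2-(tert-butyldimethylsilyloxy)-3-methylbut-3-enyl)-4-(triisopropylsilyloxy)phenyl]acryloyl}-2-(3-methylbut-2-enyl)-3-(triisopropylsilyloxy)cyclohex-2-en-1-one (C-6 labile, largely enolised) | C=C(C)[C@H](O[Si](C)(C)C(C)(C)C)Cc1cc(/C=C/C(=O)C2CCC(O[Si](C(C)C)(C(C)C)C(C)C)=C(CC=C(C)C)C2=O)ccc1O[Si](C(C)C)(C(C)C)C(C)C | intermediate (precursor of the key step)
22 | sodium enolate of 21, drawn as the ring C-1 enolate | C=C(C)[C@H](O[Si](C)(C)C(C)(C)C)Cc1cc(/C=C/C(=O)C2=C([O-])C(CC=C(C)C)=C(O[Si](C(C)C)(C(C)C)C(C)C)CC2)ccc1O[Si](C(C)C)(C(C)C)C(C)C.[Na+] | intermediate (not isolated)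
23 | 6-(phenylselanyl) derivative of 21 (both C-6 epimers) | C=C(C)[C@H](O[Si](C)(C)C(C)(C)C)Cc1cc(/C=C/C(=O)C2([Se]c3ccccc3)CCC(O[Si](C(C)C)(C(C)C)C(C)C)=C(CC=C(C)C)C2=O)ccc1O[Si](C(C)C)(C(C)C)C(C)C | intermediate (not isolated)
24 | 6-(phenylseleninyl) derivative of 21 (selenoxide) | C=C(C)[C@H](O[Si](C)(C)C(C)(C)C)Cc1cc(/C=C/C(=O)C2([Se](=O)c3ccccc3)CCC(O[Si](C(C)C)(C(C)C)C(C)C)=C(CC=C(C)C)C2=O)ccc1O[Si](C(C)C)(C(C)C)C(C)C | intermediate (not isolated)
25 | (E)-2-{3-[3-((R)-2-(tert-butyldimethylsilyloxy)-3-methylbut-3-enyl)-4-(triisopropylsilyloxy)phenyl]acryloyl}-6-(3-methylbut-2-enyl)-5-(triisopropylsilyloxy)cyclohexa-2,5-dien-1-one | C=C(C)[C@H](O[Si](C)(C)C(C)(C)C)Cc1cc(/C=C/C(=O)C2=CCC(O[Si](C(C)C)(C(C)C)C(C)C)=C(CC=C(C)C)C2=O)ccc1O[Si](C(C)C)(C(C)C)C(C)C | intermediate (not isolated)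
26 | (E)-3-{3-[(R)-2-(tert-butyldimethylsilyloxy)-3-methylbut-3-enyl]-4-(triisopropylsilyloxy)phenyl}-1-[2-hydroxy-3-(3-methylbut-2-enyl)-4-(triisopropylsilyloxy)phenyl]prop-2-en-1-one | C=C(C)[C@H](O[Si](C)(C)C(C)(C)C)Cc1cc(/C=C/C(=O)c2ccc(O[Si](C(C)C)(C(C)C)C(C)C)c(CC=C(C)C)c2O)ccc1O[Si](C(C)C)(C(C)C)C(C)C | intermediate (product of the key step)
27 | (E)-1-[2,4-dihydroxy-3-(3-methylbut-2-enyl)phenyl]-3-{4-hydroxy-3-[(R)-2-hydroxy-3-methylbut-3-enyl]phenyl}prop-2-en-1-one | C=C(C)[C@H](O)Cc1cc(/C=C/C(=O)c2ccc(O)c(CC=C(C)C)c2O)ccc1O | target

## Step count and least certain steps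

Total: 13 steps. Longest linear sequence: 11 steps (5 to 27, steps 3 to 13); the ring A branch (1 to 4) has two steps before the coupling.

Step 12 (key step). The most likely failure is transfer of electrophilic selenium (from PhSeCl or from PhSeOH released in the elimination) to the trisubstituted alkenes, or conjugate closure of the enolate oxygen onto the enone before selenenylation. Both are possible because the substrate holds four alkenes and an internal Michael acceptor. The fallback sets out from 21 and comes back at 26: direct dehydrogenation with 2,3-dichloro-5,6-dicyano-1,4-benzoquinone (1.1 equiv, 1,4-dioxane, rt). Hydride abstraction from the C-5'/C-6' methylene pair of the enolised diketone and proton loss lead to the same aromatic ring whichever methylene reacts first, with neither base nor selenium present. This path makes no compound outside the list, which the entry F0 records.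

Step 11. The most likely failure is conjugate addition of the dienolate to the β-carbon of the cinnamoyl unit, or proton transfer from the product that stalls the acylation; the acyl donor is also an enone, and 21 is far more acidic than 4. The fallback sets out from 16 and 4, comes back at 21, and replaces acyl transfer by aldol addition and oxidation. Bromine–lithium exchange on 16 (n-C4H9Li, THF, −78 °C) would give the aryllithium (R)-{2-[2-(tert-butyldimethylsilyloxy)-3-methylbut-3-enyl]-4-lithiophenoxy}triisopropylsilane F1, and formylation with N,N-dimethylformamide would give 3-[(R)-2-(tert-butyldimethylsilyloxy)-3-methylbut-3-enyl]-4-(triisopropylsilyloxy)benzaldehyde F2. A Wittig reaction with (triphenylphosphoranylidene)acetaldehyde (toluene, 80 °C) would then give (E)-3-{3-[(R)-2-(tert-butyldimethylsilyloxy)-3-methylbut-3-enyl]-4-(triisopropylsilyloxy)phenyl}acrylaldehyde F3. Dienolate 20 (1.1 equiv, made from 4 as in step 11, −78 °C) should add 1,2 to F3 to give the aldol 6-{(E)-1-hydroxy-3-[3-((R)-2-(tert-butyldimethylsilyloxy)-3-methylbut-3-enyl)-4-(triisopropylsilyloxy)phenyl]prop-2-enyl}-2-(3-methylbut-2-enyl)-3-(triisopropylsilyloxy)cyclohex-2-en-1-one F4, as a mixture of diastereomers that does not matter, and Dess–Martin oxidation (NaHCO3, CH2Cl2) of F4 would give 21.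

Step 7. The most likely failure is insufficient facial discrimination between the CH2Ar and isopropenyl flanks, with some conjugate reduction; the two flanks differ less in size than aryl and methyl. The fallback sets out from 13, comes back at 15, and replaces asymmetric reduction by resolution. Luche reduction (NaBH4, CeCl3·7H2O, MeOH, −40 °C) would give racemic 1-[5-bromo-2-(triisopropylsilyloxy)phenyl]-3-methylbut-3-en-2-ol F5. Sharpless kinetic resolution (Ti(OiPr)4, L-(+)-diisopropyl tartrate, t-BuOOH 0.6 equiv, 4 Å sieves, CH2Cl2, −20 °C) should then epoxidise the (S)-enantiomer to (1S)-2-[5-bromo-2-(triisopropylsilyloxy)phenyl]-1-[(2R)-2-methyloxiran-2-yl]ethan-1-ol F6 and leave 15, which is separated by chromatography.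

Step 13. The most likely failure is incomplete cleavage of the hindered secondary silyl ether; forcing it with excess unbuffered fluoride risks base-induced closure of the 2'-oxygen onto the enone. The fallback sets out from 26 and comes back at 27 in two stages with different reagents. Brief treatment with n-Bu4NF/AcOH at 0 °C should remove only the two aryl silyl groups and give (E)-3-{3-[(R)-2-(tert-butyldimethylsilyloxy)-3-methylbut-3-enyl]-4-hydroxyphenyl}-1-[2,4-dihydroxy-3-(3-methylbut-2-enyl)phenyl]prop-2-en-1-one F7. The remaining alkyl silyl ether of F7 is then cleaved under non-basic conditions with HF·pyridine buffered with pyridine (THF, 0 °C → rt) to give 27.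

## Further compounds

F0 | step 12 | none | none
F1 | step 11 | (R)-{2-[2-(tert-butyldimethylsilyloxy)-3-methylbut-3-enyl]-4-lithiophenoxy}triisopropylsilane | C=C(C)[C@H](O[Si](C)(C)C(C)(C)C)Cc1cc([Li])ccc1O[Si](C(C)C)(C(C)C)C(C)C
F2 | step 11 | 3-[(R)-2-(tert-butyldimethylsilyloxy)-3-methylbut-3-enyl]-4-(triisopropylsilyloxy)benzaldehyde | C=C(C)[C@H](O[Si](C)(C)C(C)(C)C)Cc1cc(C=O)ccc1O[Si](C(C)C)(C(C)C)C(C)C
F3 | step 11 | (E)-3-{3-[(R)-2-(tert-butyldimethylsilyloxy)-3-methylbut-3-enyl]-4-(triisopropylsilyloxy)phenyl}acrylaldehyde | C=C(C)[C@H](O[Si](C)(C)C(C)(C)C)Cc1cc(/C=C/C=O)ccc1O[Si](C(C)C)(C(C)C)C(C)C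
F4 | step 11 | 6-{(E)-1-hydroxy-3-[3-((R)-2-(tert-butyldimethylsilyloxy)-3-methylbut-3-enyl)-4-(triisopropylsilyloxy)phenyl]prop-2-enyl}-2-(3-methylbut-2-enyl)-3-(triisopropylsilyloxy)cyclohex-2-en-1-one | C=C(C)[C@H](O[Si](C)(C)C(C)(C)C)Cc1cc(/C=C/C(O)C2CCC(O[Si](C(C)C)(C(C)C)C(C)C)=C(CC=C(C)C)C2=O)ccc1O[Si](C(C)C)(C(C)C)C(C)C
F5 | step 7 | racemic 1-[5-bromo-2-(triisopropylsilyloxy)phenyl]-3-methylbut-3-en-2-ol | C=C(C)C(O)Cc1cc(Br)ccc1O[Si](C(C)C)(C(C)C)C(C)C
F6 | step 7 | (1S)-2-[5-bromo-2-(triisopropylsilyloxy)phenyl]-1-[(2R)-2-methyloxiran-2-yl]ethan-1-ol | C[C@@]1(CO1)[C@@H](O)Cc1cc(Br)ccc1O[Si](C(C)C)(C(C)C)C(C)C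
F7 | step 13 | (E)-3-{3-[(R)-2-(tert-butyldimethylsilyloxy)-3-methylbut-3-enyl]-4-hydroxyphenyl}-1-[2,4-dihydroxy-3-(3-methylbut-2-enyl)phenyl]prop-2-en-1-one | C=C(C)[C@H](O[Si](C)(C)C(C)(C)C)Cc1cc(/C=C/C(=O)c2ccc(O)c(CC=C(C)C)c2O)ccc1O
A1 | alternative 1 | (E)-1-[2-hydroxy-4-(2-methylbut-3-en-2-yloxy)phenyl]-3-{3-[((R)-3,3-dimethyloxiran-2-yl)methyl]-4-(methoxymethoxy)phenyl}prop-2-en-1-one | C=CC(C)(C)Oc1ccc(C(=O)/C=C/c2ccc(OCOC)c(C[C@H]3OC3(C)C)c2)c(O)c1
A2 | alternative 1 | (E)-1-[2-hydroxy-4-(2-methylbut-3-en-2-yloxy)phenyl]-3-[4-(methoxymethoxy)-3-(3-methylbut-2-enyl)phenyl]prop-2-en-1-one | C=CC(C)(C)Oc1ccc(C(=O)/C=C/c2ccc(OCOC)c(CC=C(C)C)c2)c(O)c1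
A3 | alternative 2 | (E)-3-{3-[(R)-2-(tert-butyldimethylsilyloxy)-3-methylbut-3-enyl]-4-(tert-butyldimethylsilyloxy)phenyl}-1-[2,4-dihydroxy-3-(3-methylbut-2-enyl)phenyl]prop-2-en-1-one | C=C(C)[C@H](O[Si](C)(C)C(C)(C)C)Cc1cc(/C=C/C(=O)c2ccc(O)c(CC=C(C)C)c2O)ccc1O[Si](C)(C)C(C)(C)C
A4 | alternative 2 | 1-methoxy-2-(3-methylbut-2-enyl)-1,3-bis(trimethylsilyloxy)buta-1,3-diene | COC(O[Si](C)(C)C)=C(CC=C(C)C)C(=C)O[Si](C)(C)C
A5 | alternative 2 | (E)-1-{3-[(R)-2-(tert-butyldimethylsilyloxy)-3-methylbut-3-enyl]-4-(tert-butyldimethylsilyloxy)phenyl}pent-1-en-4-yn-3-one | C=C(C)[C@H](O[Si](C)(C)C(C)(C)C)Cc1cc(/C=C/C(=O)C#C)ccc1O[Si](C)(C)C(C)(C)C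
A6 | alternative 3 | (E)-1-[2,4-bis(methoxymethoxy)-3-(3-methylbut-2-enyl)phenyl]-3-{3-[(R)-2-(tert-butyldimethylsilyloxy)-3-methylbut-3-enyl]-4-(methoxymethoxy)phenyl}prop-2-en-1-one | C=C(C)[C@H](O[Si](C)(C)C(C)(C)C)Cc1cc(/C=C/C(=O)c2ccc(OCOC)c(CC=C(C)C)c2OCOC)ccc1OCOC
A7 | alternative 3 | 1-iodo-2,4-bis(methoxymethoxy)-3-(3-methylbut-2-enyl)benzene | COCOc1ccc(I)c(OCOC)c1CC=C(C)C
A8 | alternative 3 | (R)-tert-butyl{1-[2-(methoxymethoxy)-5-vinylphenyl]-3-methylbut-3-en-2-yloxy}dimethylsilane | C=C(C)[C@H](O[Si](C)(C)C(C)(C)C)Cc1cc(C=C)ccc1OCOC
A9 | alternative 3 | carbon monoxide | [C-]#[O+]
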